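**Plan**
- Retrosynthesis: remove the thirteen benzyl ethers and both gallate esters, then cut the C4(upper)–C8(lower) interflavan bond (C4-activated epiafzelechin as electrophile, C8 of epicatechin as nucleophile). In ring C of each flavan, cut O1–C8a and C2–C3, which leads to one fluoro ketone and two benzaldehydes.
- Enabling feature: in ring C, C4 lies between C3 and ring-A carbon C4a and is ortho to C8a. As a ketone it acidifies C3–H (the enolate is the C3 nucleophile) and activates a C8a–F bond for displacement by the aldolate oxygen O1, so aldehyde plus enolate should close ring C in one operation.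
- Forward: ring A comes intact from 1,3,5-trifluorobenzene and ring C is closed by the aldol–SNAr annulation. The C4 oxygen helper is then removed by reduction and acid-mediated 1,2-carbonyl transposition, which leaves C4 as CH2 and C3 as a ketone.
- Stereochemistry: C2 and C3 of each unit (2R,3R, cis) come from asymmetric hydrogenation with dynamic kinetic resolution of the racemic flavan-3-ones over RuCl2[(S)-xylbinap][(S)-daipen]. Upper C4 (4R, 4β) comes from attack of the lower unit anti to the 3-oxygen of the upper unit.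
- Both units are made from the same fluoro ketone 5; coupling, double galloylation and global hydrogenolysis finish the route.

Key step: step 3

Remark: 9, 10, 16 and 17 are racemates of fixed relative configuration, drawn as one enantiomer; 11 and 18 are racemates drawn without configuration, since C2 is reset in steps 6 and 10.

**Route**

Step 1
Reactants: 1 1,3,5-trifluorobenzene; 2 N,2-dimethoxy-N-methylacetamide
Product: 4 2-methoxy-1-(2,4,6-trifluorophenyl)ethan-1-one, via 2,4,6-trifluorophenyllithium 3 (not isolated)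
Conditions: n-BuLi, THF, −78 °C; then 2, −78 → −20 °C; aq. NH4Cl
Reagents that add atoms: none
Why: Fluorine-directed ortho-lithiation gives the aryllithium below the temperature of benzyne formation, and Weinreb amide acylation should stop at the ketone through the chelated tetrahedral intermediate.

Step 2
Reactants: 4 2-methoxy-1-(2,4,6-trifluorophenyl)ethan-1-one
Product: 5 1-[2,4-bis(benzyloxy)-6-fluorophenyl]-2-methoxyethan-1-one
Conditions: BnOH (2.1 equiv), NaH (2.1 equiv), DMF, 0 → 25 °C
Reagents that add atoms: benzyl alcohol, OCc1ccccc1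
Why: Double SNAr, in which the acyl group activates the para fluorine and then one of the two equivalent ortho fluorines; the two alkoxy groups introduced should slow the third substitution so that one C–F bond is kept for the key step.

Step 3
Reactants: 5 1-[2,4-bis(benzyloxy)-6-fluorophenyl]-2-methoxyethan-1-one; 6 3,4-bis(benzyloxy)benzaldehyde
Product: 9 (±)-(2R*,3R*)-5,7-bis(benzyloxy)-2-[3,4-bis(benzyloxy)phenyl]-3-methoxychroman-4-one (2,3-trans), via lithium enolate 7 (not isolated), via lithium aldolate 8 (not isolated)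
Conditions: LiN(SiMe3)2, THF, −78 °C; 6, −78 → 0 °C; then DMPU, 25 → 50 °C
Reagents that add atoms: none
Why: Proposed new method: the chelated lithium (Z)-enolate 7 adds through C3 to aldehyde 6 and forms C2–C3; the aldolate oxygen O1 of 8 then attacks C8a in an addition–elimination through a Meisenheimer complex stabilised by the ortho C4 carbonyl, expels fluoride and forms O1–C8a, so that ring C closes in a six-membered mode, 6-exo with respect to the C–F bond that breaks. The closest known reaction types are the one-pot acylation/SNAr synthesis of flavones and 4-quinolones from 2'-fluoroacetophenones and the tandem Michael–SNAr and aldol–SNAr annulations of ortho-fluoroaryl ketones. C2 and C3 are formed without absolute control; their relative configuration is under thermodynamic control (reversible aldol, enolisable C3–H) and should settle as the trans diequatorial isomer. Both centres are provisional, since C3 becomes sp2 in step 5 and C2 is reset in step 6. The step needs O-arylation to outrun retro-aldol drift and dehydration: the SNAr is irreversible and drains the aldol equilibrium, the 3-oxygen is an ether and cannot close a five-membered coumaranone, and only C8a still carries fluorine.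

Step 4
Reactants: 9 (±)-(2R*,3R*)-5,7-bis(benzyloxy)-2-[3,4-bis(benzyloxy)phenyl]-3-methoxychroman-4-one
Product: 10 (±)-2,3-trans-5,7-bis(benzyloxy)-2-[3,4-bis(benzyloxy)phenyl]-3-methoxychroman-4-ol (C4 epimers)
Conditions: NaBH4, THF/MeOH, 0 °C; used crude
Reagents that add atoms: none
Why: Borohydride 1,2-reduction of the aryl ketone, as in the reduction of dihydroflavonols to flavan-3,4-diols; the C4 configuration is immaterial because C4 is ionised in step 5.

Step 5
Reactants: 10 (±)-2,3-trans-5,7-bis(benzyloxy)-2-[3,4-bis(benzyloxy)phenyl]-3-methoxychroman-4-ol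
Product: 11 (±)-5,7-bis(benzyloxy)-2-[3,4-bis(benzyloxy)phenyl]chroman-3-one
Conditions: TsOH·H2O (cat.), THF/H2O, 40 °C, high dilution
Reagents that add atoms: water, O
Why: Acid ionises the doubly alkoxy-stabilised benzylic C4–OH, and loss of the C3 proton (or a 1,2-hydride shift) gives the 3-methoxy enol ether/oxocarbenium, which hydrolyses to the ketone; this is a pinacol-type 1,2-carbonyl transposition, as in the acid dehydration of chroman-3,4-diols to chroman-3-ones, and it leaves C4 as CH2.

Step 6
Reactants: 11 (±)-5,7-bis(benzyloxy)-2-[3,4-bis(benzyloxy)phenyl]chroman-3-one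
Product: 12 (2R,3R)-5,7-bis(benzyloxy)-2-[3,4-bis(benzyloxy)phenyl]chroman-3-ol (5,7,3',4'-tetra-O-benzyl-(−)-epicatechin)
Conditions: RuCl2[(S)-xylbinap][(S)-daipen] (cat.), t-BuOK (cat.), H2 (10 atm), i-PrOH/toluene, 25 °C
Reagents that add atoms: none
Why: Noyori-type asymmetric hydrogenation with dynamic kinetic resolution, as for racemic 2-arylcyclohexanones: C2–H (alpha to the ketone, benzylic, alpha to O1) racemises under base, the catalyst should reduce the 2R enantiomer faster and deliver hydride to C3 anti to the 2-aryl group, so both centres of the cis (2R,3R) alcohol are catalyst-controlled (the antipodal catalyst is used if the sense of induction proves opposite).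

Step 7
Reactants: 5 1-[2,4-bis(benzyloxy)-6-fluorophenyl]-2-methoxyethan-1-one; 13 4-(benzyloxy)benzaldehyde
Product: 16 (±)-(2R*,3R*)-5,7-bis(benzyloxy)-2-[4-(benzyloxy)phenyl]-3-methoxychroman-4-one (2,3-trans), via sodium enolate 14 (not isolated), via sodium aldolate 15 (not isolated)
Conditions: NaN(SiMe3)2, THF, −78 °C; 13, −78 → 0 °C; then DMPU, 0 → 40 °C
Reagents that add atoms: none
Why: Proposed new method: the same annulation as in step 3, in which C3 of sodium enolate 14 adds to the aldehyde (C2–C3) and the oxygen of aldolate 15 displaces the ortho fluorine activated by the C4 carbonyl (O1–C8a, six-membered addition–elimination); sodium is chosen because 13 lacks the meta-benzyloxy group and is the less electrophilic aldehyde, so the more ionic and more nucleophilic sodium alkoxide is used to make the irreversible ring closure outpace the less favourable aldol equilibrium, the closest known types being the acylation/SNAr flavone synthesis from 2'-fluoroacetophenones and tandem aldol–SNAr annulations, and the stereocentres are again provisional.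

Step 8
Reactants: 16 (±)-(2R*,3R*)-5,7-bis(benzyloxy)-2-[4-(benzyloxy)phenyl]-3-methoxychroman-4-one
Product: 17 (±)-2,3-trans-5,7-bis(benzyloxy)-2-[4-(benzyloxy)phenyl]-3-methoxychroman-4-ol (C4 epimers)
Conditions: NaBH4, THF/MeOH, 0 °C; used crude
Reagents that add atoms: none
Why: Borohydride 1,2-reduction of the aryl ketone, as in step 4.

Step 9
Reactants: 17 (±)-2,3-trans-5,7-bis(benzyloxy)-2-[4-(benzyloxy)phenyl]-3-methoxychroman-4-ol
Product: 18 (±)-5,7-bis(benzyloxy)-2-[4-(benzyloxy)phenyl]chroman-3-one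
Conditions: TsOH·H2O (cat.), THF/H2O, 40 °C, high dilution
Reagents that add atoms: water, O
Why: Pinacol-type 1,2-carbonyl transposition as in step 5 (ionisation at C4, enol ether/oxocarbenium at C3, hydrolysis).

Step 10
Reactants: 18 (±)-5,7-bis(benzyloxy)-2-[4-(benzyloxy)phenyl]chroman-3-one
Product: 19 (2R,3R)-5,7-bis(benzyloxy)-2-[4-(benzyloxy)phenyl]chroman-3-ol (5,7,4'-tri-O-benzyl-(−)-epiafzelechin)
Conditions: RuCl2[(S)-xylbinap][(S)-daipen] (cat.), t-BuOK (cat.), H2 (10 atm), i-PrOH/toluene, 25 °C
Reagents that add atoms: none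
Why: Asymmetric hydrogenation with dynamic kinetic resolution as in step 6; the catalyst should set 2R and 3R (cis) together.

Step 11
Reactants: 19 5,7,4'-tri-O-benzyl-(−)-epiafzelechin
Product: 20 (2R,3R,4S)-5,7-bis(benzyloxy)-2-[4-(benzyloxy)phenyl]-4-(2-ethoxyethoxy)chroman-3-ol (4β-(2-ethoxyethoxy) derivative)
Conditions: DDQ, 2-ethoxyethanol, CH2Cl2, 25 °C
Reagents that add atoms: 2-ethoxyethanol, CCOCCO
Why: DDQ benzylic oxidation by hydride abstraction at the electron-rich C4 position, with capture by the alcohol trans to the 3-hydroxyl group; this is the standard C4 activation of benzylated flavan-3-ols.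

Step 12
Reactants: 20 4β-(2-ethoxyethoxy)-5,7,4'-tri-O-benzylepiafzelechin; 12 5,7,3',4'-tetra-O-benzyl-(−)-epicatechin
Product: 21 5,7,4'-tri-O-benzylepiafzelechin-(4β→8)-5,7,3',4'-tetra-O-benzylepicatechin
Conditions: TMSOTf (cat.), CH2Cl2, −78 °C; 12 in threefold excess (recovered)
Reagents that add atoms: none
Why: Lewis-acid-promoted Friedel–Crafts alkylation: the C4–O bond of 20 is ionised and C8 of 12 (the less hindered nucleophilic ring-A position, C6 lying between two benzyloxy groups) attacks C4 anti to the 3-hydroxyl and 2-aryl groups, which should give the 4β (4R, 3,4-trans) 4→8 linkage; the excess of 12 suppresses chain extension.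

Step 13
Reactants: 21 hepta-O-benzyl dimer diol; 22 3,4,5-tris(benzyloxy)benzoic acid
Product: 23 3-O-[3,4,5-tris(benzyloxy)benzoyl]-5,7,4'-tri-O-benzylepiafzelechin-(4β→8)-3-O-[3,4,5-tris(benzyloxy)benzoyl]-5,7,3',4'-tetra-O-benzylepicatechin
Conditions: 22 (4 equiv), DCC, DMAP, CH2Cl2, 25 °C
Reagents that add atoms: none
Why: Steglich esterification of both secondary 3-hydroxyl groups with excess acid; no stereocentre is touched.

Step 14
Reactants: 23 tridecabenzyl bis-gallate
Product: 24 epiafzelechin 3-O-gallate-(4β→8)-epicatechin 3-O-gallate (target)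
Conditions: H2 (1 atm), Pd(OH)2/C, THF/MeOH/H2O, 25 °C
Reagents that add atoms: none
Why: Hydrogenolysis of all thirteen benzyl ethers under neutral conditions, which should leave the gallate esters and the interflavan bond intact.

**Compound list**

1 | 1,3,5-trifluorobenzene | Fc1cc(F)cc(F)c1 | starting material
2 | N,2-dimethoxy-N-methylacetamide | COCC(=O)N(C)OC | starting material
3 | 2,4,6-trifluorophenyllithium | [Li]c1c(F)cc(F)cc1F | intermediate
4 | 2-methoxy-1-(2,4,6-trifluorophenyl)ethan-1-one | COCC(=O)c1c(F)cc(F)cc1F | intermediate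
5 | 1-[2,4-bis(benzyloxy)-6-fluorophenyl]-2-methoxyethan-1-one | COCC(=O)c1c(F)cc(OCc2ccccc2)cc1OCc1ccccc1 | intermediate
6 | 3,4-bis(benzyloxy)benzaldehyde | O=Cc1ccc(OCc2ccccc2)c(OCc2ccccc2)c1 | starting material
7 | lithium (Z)-enolate of 5 | [Li]O/C(=C\OC)c1c(F)cc(OCc2ccccc2)cc1OCc1ccccc1 | intermediate
8 | lithium aldolate from 7 and 6 (diastereomer mixture) | COC(C(=O)c1c(F)cc(OCc2ccccc2)cc1OCc1ccccc1)C(O[Li])c1ccc(OCc2ccccc2)c(OCc2ccccc2)c1 | intermediate
9 | (±)-(2R*,3R*)-5,7-bis(benzyloxy)-2-[3,4-bis(benzyloxy)phenyl]-3-methoxychroman-4-one | O=C1c2c(OCc3ccccc3)cc(OCc3ccccc3)cc2O[C@H](c2ccc(OCc3ccccc3)c(OCc3ccccc3)c2)[C@H]1OC | intermediate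
10 | (±)-2,3-trans-5,7-bis(benzyloxy)-2-[3,4-bis(benzyloxy)phenyl]-3-methoxychroman-4-ol (C4 epimers) | OC1c2c(OCc3ccccc3)cc(OCc3ccccc3)cc2O[C@H](c2ccc(OCc3ccccc3)c(OCc3ccccc3)c2)[C@H]1OC | intermediate
11 | (±)-5,7-bis(benzyloxy)-2-[3,4-bis(benzyloxy)phenyl]chroman-3-one | O=C1Cc2c(OCc3ccccc3)cc(OCc3ccccc3)cc2OC1c1ccc(OCc2ccccc2)c(OCc2ccccc2)c1 | intermediate
12 | (2R,3R)-5,7-bis(benzyloxy)-2-[3,4-bis(benzyloxy)phenyl]chroman-3-ol | c1(OCc2ccccc2)cc(OCc2ccccc2)c2c(c1)O[C@H](c1ccc(OCc3ccccc3)c(OCc3ccccc3)c1)[C@H](O)C2 | intermediate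
13 | 4-(benzyloxy)benzaldehyde | O=Cc1ccc(OCc2ccccc2)cc1 | starting material
14 | sodium (Z)-enolate of 5 | [Na]O/C(=C\OC)c1c(F)cc(OCc2ccccc2)cc1OCc1ccccc1 | intermediate
15 | sodium aldolate from 14 and 13 (diastereomer mixture) | COC(C(=O)c1c(F)cc(OCc2ccccc2)cc1OCc1ccccc1)C(O[Na])c1ccc(OCc2ccccc2)cc1 | intermediate
16 | (±)-(2R*,3R*)-5,7-bis(benzyloxy)-2-[4-(benzyloxy)phenyl]-3-methoxychroman-4-one | O=C1c2c(OCc3ccccc3)cc(OCc3ccccc3)cc2O[C@H](c2ccc(OCc3ccccc3)cc2)[C@H]1OC | intermediate
17 | (±)-2,3-trans-5,7-bis(benzyloxy)-2-[4-(benzyloxy)phenyl]-3-methoxychroman-4-ol (C4 epimers) | OC1c2c(OCc3ccccc3)cc(OCc3ccccc3)cc2O[C@H](c2ccc(OCc3ccccc3)cc2)[C@H]1OC | intermediate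
18 | (±)-5,7-bis(benzyloxy)-2-[4-(benzyloxy)phenyl]chroman-3-one | O=C1Cc2c(OCc3ccccc3)cc(OCc3ccccc3)cc2OC1c1ccc(OCc2ccccc2)cc1 | intermediate
19 | (2R,3R)-5,7-bis(benzyloxy)-2-[4-(benzyloxy)phenyl]chroman-3-ol | c1(OCc2ccccc2)cc(OCc2ccccc2)c2c(c1)O[C@H](c1ccc(OCc3ccccc3)cc1)[C@H](O)C2 | intermediate
20 | (2R,3R,4S)-5,7-bis(benzyloxy)-2-[4-(benzyloxy)phenyl]-4-(2-ethoxyethoxy)chroman-3-ol | O[C@@H]1[C@@H](OCCOCC)c2c(OCc3ccccc3)cc(OCc3ccccc3)cc2O[C@@H]1c1ccc(OCc2ccccc2)cc1 | intermediate
21 | 5,7,4'-tri-O-benzylepiafzelechin-(4β→8)-5,7,3',4'-tetra-O-benzylepicatechin | O[C@@H]1[C@@H](c2c(OCc4ccccc4)cc(OCc4ccccc4)c3c2O[C@H](c2ccc(OCc4ccccc4)c(OCc4ccccc4)c2)[C@H](O)C3)c2c(OCc4ccccc4)cc(OCc4ccccc4)cc2O[C@@H]1c1ccc(OCc4ccccc4)cc1 | intermediate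
22 | 3,4,5-tris(benzyloxy)benzoic acid | OC(=O)c1cc(OCc2ccccc2)c(OCc2ccccc2)c(OCc2ccccc2)c1 | starting material
23 | tridecabenzyl ether of the target (bis-gallate of 21) | O=C(O[C@@H]1[C@@H](c2c(OCc4ccccc4)cc(OCc4ccccc4)c3c2O[C@H](c2ccc(OCc4ccccc4)c(OCc4ccccc4)c2)[C@H](OC(=O)c2cc(OCc4ccccc4)c(OCc4ccccc4)c(OCc4ccccc4)c2)C3)c2c(OCc4ccccc4)cc(OCc4ccccc4)cc2O[C@@H]1c1ccc(OCc4ccccc4)cc1)c1cc(OCc4ccccc4)c(OCc4ccccc4)c(OCc4ccccc4)c1 | intermediate
24 | epiafzelechin 3-O-gallate-(4β→8)-epicatechin 3-O-gallate | O=C(O[C@@H]1[C@@H](c2c(O)cc(O)c3c2O[C@H](c2ccc(O)c(O)c2)[C@H](OC(=O)c2cc(O)c(O)c(O)c2)C3)c2c(O)cc(O)cc2O[C@@H]1c1ccc(O)cc1)c1cc(O)c(O)c(O)c1 | target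

**Step count and risks**

Total: 14 steps. Longest linear sequence: 10 steps (1, 2, 7, 8, 9, 10, 11, 12, 13, 14).

Most likely to fail:

Step 3 (Proposed new method). The aldolate may drift back by retro-aldol or dehydrate to the α-methoxychalcone before the lithium alkoxide displaces fluoride, or the SNAr may be too slow on the twisted, doubly alkoxylated aryl ketone. The fallback separates the two bond formations and uses known chemistry. It sets out from 5, which is converted (TMSOTf, Et3N, CH2Cl2) into the trimethylsilyl enol ether F1. A Mukaiyama aldol addition of F1 to 6 (BF3·OEt2, CH2Cl2, −78 °C) should give, after aqueous work-up, the β-hydroxy ketone F2, which is isolated. F2 is then cyclised by intramolecular SNAr (K2CO3, DMF, 60 °C), and the route is rejoined at 9.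

Step 7 (Proposed new method). The same competition between retro-aldol/dehydration and ring closure applies with the less electrophilic 4-(benzyloxy)benzaldehyde, and a sodium aldolate reverts more easily than a lithium one. The fallback again sets out from 5 by way of the trimethylsilyl enol ether F1. Its Mukaiyama aldol addition to 13 (BF3·OEt2, CH2Cl2, −78 °C) should give the β-hydroxy ketone F3, whose separate SNAr cyclisation (K2CO3, DMF, 60 °C) returns to the route at 16.

Step 6. Enantiodiscrimination by the catalyst may be insufficient, or C2 may racemise more slowly than the ketone is reduced, so that the alcohol is formed with low enantiomeric purity. The fallback replaces dynamic kinetic resolution by diastereoselective reduction and physical resolution. It sets out from 11, which is reduced with LiBH(s-Bu)3 (THF, −78 °C) to the racemic cis alcohol, that is 12 together with the (2S,3S)-alcohol F4. The enantiomers are separated by preparative chromatography on a chiral stationary phase, and the route is rejoined at 12. F4 is reoxidised to 11 with Dess–Martin periodinane and recycled. The same measure would serve for step 10.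

**Further compounds**

F1 | step 3 | (Z)-{1-[2,4-bis(benzyloxy)-6-fluorophenyl]-2-methoxyethenyl}oxy(trimethyl)silane | CO/C=C(\O[Si](C)(C)C)c1c(F)cc(OCc2ccccc2)cc1OCc1ccccc1
F2 | step 3 | 1-[2,4-bis(benzyloxy)-6-fluorophenyl]-3-[3,4-bis(benzyloxy)phenyl]-3-hydroxy-2-methoxypropan-1-one (diastereomer mixture) | COC(C(=O)c1c(F)cc(OCc2ccccc2)cc1OCc1ccccc1)C(O)c1ccc(OCc2ccccc2)c(OCc2ccccc2)c1
F3 | step 7 | 1-[2,4-bis(benzyloxy)-6-fluorophenyl]-3-[4-(benzyloxy)phenyl]-3-hydroxy-2-methoxypropan-1-one (diastereomer mixture) | COC(C(=O)c1c(F)cc(OCc2ccccc2)cc1OCc1ccccc1)C(O)c1ccc(OCc2ccccc2)cc1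
F4 | step 6 | (2S,3S)-5,7-bis(benzyloxy)-2-[3,4-bis(benzyloxy)phenyl]chroman-3-ol | c1(OCc2ccccc2)cc(OCc2ccccc2)c2c(c1)O[C@@H](c1ccc(OCc3ccccc3)c(OCc3ccccc3)c1)[C@@H](O)C2
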